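## Retrosynthetic overview

1. Numbering: ring C1 (stereocentre) to C14 through Z-C3=C4(Me), C7=C8(CH2OH) and E-C11=C12(Me); C15 is the side-chain carbon on C1 and C16 its =CH2. The strategy rests on C1 being allylic to the exocyclic C15=C16H2 and bonded to the bare ring methylene C14H2, which is the footprint of a [3,3] shift of an allyl ester C1=C15–C16H2–O–C(=O)–C14.
2. Target 35 <= fluoride desilylation and radical decarboxylation at C14 <= 14-membered acid 32 <= Ireland–Claisen ring contraction (new bond C14–C1) of the 18-membered allylic lactone 29 under a chiral bromoborane.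
3. Lactone 29 <= lactonisation (C16–O to the C14 carboxyl) of seco acid 27 <= alkenyl–allyl coupling (C1–C2) of the Z-alkenylmagnesium reagent made from iodide 24 (propargyl alcohol, homoprenyl Grignard reagent, iodine) with the neryl-type bromide 19.
4. Bromide 19 <= Johnson–Claisen rearrangement (E-C11=C12, C13–C14–CO2Et) <= Horner–Wadsworth–Emmons olefination (C7=C8) of the nerol-derived Z aldehyde 4 (C2–C7) with the alkylated phosphonoacetate 7 (C8–C11).
5. Ring order: the 18-membered lactone is closed first (step 16) and is then contracted to the only carbocycle, the 14-membered ring (step 17).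

Key step: step 17

Remark on the protecting group: the C8–CH2O silyl ether is carried as TBDPS instead of TBS, because it has to outlast the aqueous acid of step 8; fluoride removes it at the end in the same way.

Remark on the sense of induction: the bromoborane is defined as the enantiomer that selects the alkene face giving C1 as in the target. Both enantiomers are made in the same way, and the first run shows the sense. C14 of 32 is drawn for the chair pathway and is erased in step 18.

Remark on the ester problem: the C14 ester is introduced only after the C8 ester has been reduced and silylated, so the two carboxyl groups never have to be told apart.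

## Route

Step 1
Reactants: 1 nerol
Product: 2 neryl 4-methoxybenzyl ether
Conditions: NaH, 4-methoxybenzyl chloride, Bu4NI (cat.), THF/DMF, 0 °C to rt
Reagents that add atoms: 4-methoxybenzyl chloride, COc1ccc(CCl)cc1
Why: Williamson etherification of the primary allylic alkoxide gives a C2–O protecting group that withstands the hydride, Grignard and Claisen steps and is later removed oxidatively beside the silyl ether.

Step 2
Reactants: 2 neryl 4-methoxybenzyl ether
Product: 3 6,7-epoxyneryl 4-methoxybenzyl ether (racemic)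
Conditions: mCPBA (1.0 equiv), NaHCO3, CH2Cl2, −20 to 0 °C
Reagents that add atoms: 3-chloroperoxybenzoic acid, OOC(=O)c1cccc(Cl)c1
Why: Prilezhaev epoxidation should take place at the remote, more electron-rich trisubstituted alkene, since the alkene next to the allylic oxygen is deactivated; the epoxide configuration is irrelevant because both carbons are cleaved in step 3.

Step 3
Reactants: 3 6,7-epoxyneryl 4-methoxybenzyl ether
Product: 4 (4Z)-6-[(4-methoxybenzyl)oxy]-4-methylhex-4-enal
Conditions: HIO4·2H2O, THF/Et2O, 0 °C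
Reagents that add atoms: none
Why: Periodic acid opens the epoxide and cleaves the glycol (Malaprade-type cleavage) to the C7 aldehyde and acetone without touching the Z alkene or the PMB ether.

Step 4
Reactants: 5 triethyl phosphonoacetate, 6 2-(2-bromoethyl)-1,3-dioxolane
Product: 7 ethyl 2-(diethoxyphosphoryl)-4-(1,3-dioxolan-2-yl)butanoate (racemic)
Conditions: NaH, DMSO, 60 °C (5 in excess)
Reagents that add atoms: none
Why: SN2 C-alkylation of the stabilised phosphonoacetate carbanion by the primary bromide installs C9–C11 with C11 masked as an acetal, and excess 5 suppresses dialkylation.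

Step 5
Reactants: 7 ethyl 2-(diethoxyphosphoryl)-4-(1,3-dioxolan-2-yl)butanoate, 4 (4Z)-6-[(4-methoxybenzyl)oxy]-4-methylhex-4-enal
Product: 8 ethyl (2E,6Z)-2-[2-(1,3-dioxolan-2-yl)ethyl]-8-[(4-methoxybenzyl)oxy]-6-methylocta-2,6-dienoate
Conditions: NaH, THF, 0 °C to rt
Reagents that add atoms: none
Why: Horner–Wadsworth–Emmons olefination of an unbranched aldehyde with an α-alkyl phosphonoacetate should favour the E enoate (ester trans to C6, so C6 and C9 are cis) through reversible adduct formation; any Z isomer is removed by chromatography here or after step 6.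

Step 6
Reactants: 8 ethyl (2E,6Z)-2-[2-(1,3-dioxolan-2-yl)ethyl]-8-[(4-methoxybenzyl)oxy]-6-methylocta-2,6-dienoate
Product: 9 (2E,6Z)-2-[2-(1,3-dioxolan-2-yl)ethyl]-8-[(4-methoxybenzyl)oxy]-6-methylocta-2,6-dien-1-ol
Conditions: i-Bu2AlH (2.5 equiv), CH2Cl2, −78 °C; aq. KNaC4H4O6
Reagents that add atoms: none
Why: 1,2-reduction of the conjugated ester by the aluminium hydride gives the C8 allylic alcohol with the alkene geometry intact, while the dioxolane and the PMB ether are inert at −78 °C.

Step 7
Reactants: 9 (2E,6Z)-2-[2-(1,3-dioxolan-2-yl)ethyl]-8-[(4-methoxybenzyl)oxy]-6-methylocta-2,6-dien-1-ol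
Product: 10 tert-butyldiphenylsilyl ether of 9
Conditions: TBDPSCl, imidazole, DMF, 0 °C to rt
Reagents that add atoms: tert-butyl(chloro)diphenylsilane, CC(C)(C)[Si](Cl)(c1ccccc1)c1ccccc1
Why: Imidazole-promoted silylation of the only free hydroxyl gives an acid-robust silyl ether that is orthogonal to the PMB ether.

Step 8
Reactants: 10 tert-butyldiphenylsilyl ether of 9
Product: 11 (4E,8Z)-4-{[(tert-butyldiphenylsilyl)oxy]methyl}-10-[(4-methoxybenzyl)oxy]-8-methyldeca-4,8-dienal
Conditions: 1 M HCl (aq), THF, rt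
Reagents that add atoms: water, O
Why: Acid-catalysed acetal hydrolysis frees the C11 aldehyde, and the TBDPS and PMB ethers tolerate dilute aqueous acid at room temperature.

Step 9
Reactants: 11 (4E,8Z)-4-{[(tert-butyldiphenylsilyl)oxy]methyl}-10-[(4-methoxybenzyl)oxy]-8-methyldeca-4,8-dienal, 12 isopropenylmagnesium bromide
Product: 13 (6E,10Z)-6-{[(tert-butyldiphenylsilyl)oxy]methyl}-12-[(4-methoxybenzyl)oxy]-2,10-dimethyldodeca-1,6,10-trien-3-ol (racemic)
Conditions: THF, −78 to 0 °C; aq. NH4Cl
Reagents that add atoms: none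
Why: Grignard 1,2-addition to the aldehyde gives the 2-methylallylic alcohol needed for the orthoester Claisen step; the new carbinol centre is racemic and becomes sp2 in step 10.

Step 10
Reactants: 13 (6E,10Z)-6-{[(tert-butyldiphenylsilyl)oxy]methyl}-12-[(4-methoxybenzyl)oxy]-2,10-dimethyldodeca-1,6,10-trien-3-ol, 14 triethyl orthoacetate
Product: 16 ethyl (4E,8E,12Z)-8-{[(tert-butyldiphenylsilyl)oxy]methyl}-14-[(4-methoxybenzyl)oxy]-4,12-dimethyltetradeca-4,8,12-trienoate, via mixed ketene acetal 15 (not isolated)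
Conditions: MeC(OEt)3 (excess), EtCO2H (cat.), 140 °C, EtOH distilled off
Reagents that add atoms: none
Why: Johnson–Claisen rearrangement through a chair with the C10 chain equatorial should give the E trisubstituted C11=C12 alkene and the C13–C14–CO2Et unit; the only other allylic oxygen is blocked as the PMB ether.

Step 11
Reactants: 16 ethyl (4E,8E,12Z)-8-{[(tert-butyldiphenylsilyl)oxy]methyl}-14-[(4-methoxybenzyl)oxy]-4,12-dimethyltetradeca-4,8,12-trienoate
Product: 17 ethyl (4E,8E,12Z)-8-{[(tert-butyldiphenylsilyl)oxy]methyl}-14-hydroxy-4,12-dimethyltetradeca-4,8,12-trienoate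
Conditions: DDQ, CH2Cl2/pH 7 buffer, 0 °C
Reagents that add atoms: none
Why: Oxidative cleavage of the electron-rich benzyl ether by DDQ frees the C2 hydroxyl while the silyl ether, the ester and the isolated alkenes stay untouched.

Step 12
Reactants: 17 ethyl (4E,8E,12Z)-8-{[(tert-butyldiphenylsilyl)oxy]methyl}-14-hydroxy-4,12-dimethyltetradeca-4,8,12-trienoate
Product: 19 ethyl (4E,8E,12Z)-14-bromo-8-{[(tert-butyldiphenylsilyl)oxy]methyl}-4,12-dimethyltetradeca-4,8,12-trienoate, via allylic mesylate 18 (not isolated)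
Conditions: MsCl, Et3N, THF, −40 °C; then LiBr, THF, 0 °C
Reagents that add atoms: lithium bromide, [Li+].[Br-]
Why: Sulfonylation followed by SN2 displacement with bromide at low temperature converts the primary allylic alcohol into the bromide without allylic transposition or Z-to-E isomerisation; the bromide is used at once.

Step 13
Reactants: 20 5-bromo-2-methylpent-2-ene, 21 propargyl alcohol
Product: 24 (2Z)-3-iodo-2-(4-methylpent-3-en-1-yl)prop-2-en-1-ol, via homoprenylmagnesium bromide 22 (not isolated), via cyclic alkenylmagnesium alkoxide 23 (not isolated)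
Conditions: Mg, THF; then 21, CuI (10 mol%), Et2O/THF, 0 °C to rt; then I2, −40 to 0 °C
Reagents that add atoms: iodine, II
Why: Copper-catalysed anti-carbomagnesiation of the magnesium propargyl alkoxide puts the homoprenyl group on the internal carbon and magnesium on the terminal carbon cis to CH2O in a five-membered chelate, and iodinolysis with retention gives the Z iodide; isolating it separates the alkenyl unit from the excess alkyl Grignard reagent.

Step 14
Reactants: 24 (2Z)-3-iodo-2-(4-methylpent-3-en-1-yl)prop-2-en-1-ol, 19 ethyl (4E,8E,12Z)-14-bromo-8-{[(tert-butyldiphenylsilyl)oxy]methyl}-4,12-dimethyltetradeca-4,8,12-trienoate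
Product: 26 ethyl (4E,8E,12Z,15Z)-8-{[(tert-butyldiphenylsilyl)oxy]methyl}-16-(hydroxymethyl)-4,12,20-trimethylhenicosa-4,8,12,15,19-pentaenoate, via Z-alkenylmagnesium chloride alkoxide 25 (not isolated)
Conditions: i-PrMgCl·LiCl (2.0 equiv per 24, 24 in slight excess), THF, −20 °C to rt; then Li2CuCl4 (5 mol%), 19, −40 to 0 °C
Reagents that add atoms: none
Why: O–H deprotonation and alkoxide-assisted iodine–magnesium exchange with retention give the Z-alkenylmagnesium chloride 25 free of any other reactive carbanion, and copper-catalysed allylic substitution at the primary carbon of 19 (the γ carbon C4 is fully substituted) forms C1–C2 with retention of the Z-C15=C1 and Z-C3=C4 geometries, the ethyl ester being left alone at or below 0 °C.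

Step 15
Reactants: 26 ethyl (4E,8E,12Z,15Z)-8-{[(tert-butyldiphenylsilyl)oxy]methyl}-16-(hydroxymethyl)-4,12,20-trimethylhenicosa-4,8,12,15,19-pentaenoate
Product: 27 (4E,8E,12Z,15Z)-8-{[(tert-butyldiphenylsilyl)oxy]methyl}-16-(hydroxymethyl)-4,12,20-trimethylhenicosa-4,8,12,15,19-pentaenoic acid (seco acid)
Conditions: LiOH, THF/MeOH/H2O, rt; then 1 M HCl to pH 4 at 0 °C
Reagents that add atoms: lithium hydroxide, [Li+].[OH-]
Why: Saponification of the unhindered ethyl ester gives the hydroxy acid, and the TBDPS ether is stable to aqueous hydroxide at room temperature.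

Step 16
Reactants: 27 seco acid
Product: 29 18-membered lactone (5E,9E,13Z,16Z)-9-{[(tert-butyldiphenylsilyl)oxy]methyl}-5,13-dimethyl-17-(4-methylpent-3-en-1-yl)oxacyclooctadeca-5,9,13,16-tetraen-2-one, via mixed trichlorobenzoic anhydride 28 (not isolated)
Conditions: 2,4,6-Cl3C6H2COCl, Et3N, THF, rt; then slow addition to DMAP, toluene, 80 °C, ca. 1 mM
Reagents that add atoms: none
Why: Yamaguchi macrolactonisation acylates the unhindered primary allylic hydroxyl under high dilution; an 18-membered ring with four alkenes carries little transannular strain and no stereocentre is at stake.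

Step 17
Reactants: 29 18-membered lactone
Product: 32 (1S,3E,7E,11Z,14S)-7-{[(tert-butyldiphenylsilyl)oxy]methyl}-3,11-dimethyl-14-(6-methylhepta-1,5-dien-2-yl)cyclotetradeca-3,7,11-triene-1-carboxylic acid, via boron ketene acetal 30 (not isolated), via acyloxyborane 31 (not isolated)
Conditions: trans-2-bromo-1,3-bis{[3,5-bis(trifluoromethyl)phenyl]sulfonyl}-4,5-diphenyl-1,3,2-diazaborolidine (2 equiv; one enantiomer, of the sense that gives 32; made from the bis-sulfonamide and BBr3 in CH2Cl2, then evaporated), Et3N, toluene/hexane, −78 °C, then −20 to 4 °C; aq. work-up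
Reagents that add atoms: none
Why: The Lewis-acidic bromoborane and Et3N enolise the only enolisable position (C14H2) to the boron ketene acetal 30, which on warming undergoes the [3,3]-sigmatropic shift through a six-membered chair array (C14, acyl carbon, O, C16, C15, C1), forming C14–C1 as O–C16 breaks. This is the enantioselective boron-enolate Ireland–Claisen rearrangement of allyl esters in its macrolactone ring-contraction form. The 14-membered carbocycle closes transannularly inside the 18-membered ring as the unit C(=O)–O–C16–C15 is pushed out of the ring, so no separate macrocyclic C–C bond formation is needed and the alkene can only appear as C15=C16H2. C1 is set by the C2-symmetric bis-sulfonamide ligand on boron, which tells apart the two faces of the geometrically fixed Z-C15=C1 alkene in the chair. C14 follows from the ketene-acetal geometry (C13 cis to the ring oxygen) in the same chair and is erased in step 18. The step therefore needs face selectivity only, because the single α-methylene and the stereodefined allyl unit from the carbometalation fix the site of enolisation and the position of the new alkene.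

Step 18
Reactants: 32 14-membered carboxylic acid
Product: 34 tert-butyldiphenylsilyl ether of the target, via thiohydroxamate ester 33 (not isolated)
Conditions: N-hydroxypyridine-2-thione, DCC, DMAP (cat.), CH2Cl2, dark, 0 °C to rt; then t-BuSH (excess), hν (tungsten lamp), rt
Reagents that add atoms: none
Why: Barton decarboxylation: photolysis of the O-acyl thiohydroxamate gives the C14 radical, which has no 5-exo cyclisation partner (only slower 6-exo or transannular additions are open to it) and is reduced by the excess thiol first, leaving C14 as CH2 and C1 untouched.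

Step 19
Reactants: 34 tert-butyldiphenylsilyl ether of the target
Product: 35 CNP0237384.1
Conditions: Bu4NF, THF, 0 °C to rt
Reagents that add atoms: none
Why: Fluoride cleaves the Si–O bond of the primary allylic silyl ether under conditions that leave the four alkenes and the C1 stereocentre unchanged.

## Compound list

1 | nerol, (2Z)-3,7-dimethylocta-2,6-dien-1-ol | OC/C=C(/C)CCC=C(C)C | starting material
2 | neryl 4-methoxybenzyl ether | COc1ccc(COC/C=C(/C)CCC=C(C)C)cc1 | intermediate
3 | 6,7-epoxyneryl 4-methoxybenzyl ether (racemic) | COc1ccc(COC/C=C(/C)CCC2OC2(C)C)cc1 | intermediate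
4 | (4Z)-6-[(4-methoxybenzyl)oxy]-4-methylhex-4-enal | COc1ccc(COC/C=C(/C)CCC=O)cc1 | intermediate
5 | triethyl phosphonoacetate | CCOC(=O)CP(=O)(OCC)OCC | starting material
6 | 2-(2-bromoethyl)-1,3-dioxolane | BrCCC1OCCO1 | starting material
7 | ethyl 2-(diethoxyphosphoryl)-4-(1,3-dioxolan-2-yl)butanoate (racemic) | CCOC(=O)C(CCC1OCCO1)P(=O)(OCC)OCC | intermediate
8 | ethyl (2E,6Z)-2-[2-(1,3-dioxolan-2-yl)ethyl]-8-[(4-methoxybenzyl)oxy]-6-methylocta-2,6-dienoate | CCOC(=O)/C(CCC1OCCO1)=C/CC/C(C)=C\COCc1ccc(OC)cc1 | intermediate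
9 | (2E,6Z)-2-[2-(1,3-dioxolan-2-yl)ethyl]-8-[(4-methoxybenzyl)oxy]-6-methylocta-2,6-dien-1-ol | OC/C(CCC1OCCO1)=C/CC/C(C)=C\COCc1ccc(OC)cc1 | intermediate
10 | tert-butyldiphenylsilyl ether of 9 | CC(C)(C)[Si](OC/C(CCC1OCCO1)=C/CC/C(C)=C\COCc1ccc(OC)cc1)(c1ccccc1)c1ccccc1 | intermediate
11 | (4E,8Z)-4-{[(tert-butyldiphenylsilyl)oxy]methyl}-10-[(4-methoxybenzyl)oxy]-8-methyldeca-4,8-dienal | O=CCC/C(CO[Si](c1ccccc1)(c1ccccc1)C(C)(C)C)=C\CC/C(C)=C\COCc1ccc(OC)cc1 | intermediate
12 | isopropenylmagnesium bromide | C=C(C)[Mg]Br | starting material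
13 | (6E,10Z)-6-{[(tert-butyldiphenylsilyl)oxy]methyl}-12-[(4-methoxybenzyl)oxy]-2,10-dimethyldodeca-1,6,10-trien-3-ol (racemic) | C=C(C)C(O)CC/C(CO[Si](c1ccccc1)(c1ccccc1)C(C)(C)C)=C\CC/C(C)=C\COCc1ccc(OC)cc1 | intermediate
14 | triethyl orthoacetate | CCOC(C)(OCC)OCC | starting material
15 | mixed ketene acetal (1-ethoxyvinyl ether of 13, formed in the flask) | C=C(OCC)OC(CC/C(CO[Si](c1ccccc1)(c1ccccc1)C(C)(C)C)=C\CC/C(C)=C\COCc1ccc(OC)cc1)C(C)=C | intermediate
16 | ethyl (4E,8E,12Z)-8-{[(tert-butyldiphenylsilyl)oxy]methyl}-14-[(4-methoxybenzyl)oxy]-4,12-dimethyltetradeca-4,8,12-trienoate | CCOC(=O)CC/C(C)=C/CC/C(CO[Si](c1ccccc1)(c1ccccc1)C(C)(C)C)=C\CC/C(C)=C\COCc1ccc(OC)cc1 | intermediate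
17 | ethyl (4E,8E,12Z)-8-{[(tert-butyldiphenylsilyl)oxy]methyl}-14-hydroxy-4,12-dimethyltetradeca-4,8,12-trienoate | CCOC(=O)CC/C(C)=C/CC/C(CO[Si](c1ccccc1)(c1ccccc1)C(C)(C)C)=C\CC/C(C)=C\CO | intermediate
18 | allylic mesylate of 17 (formed in the flask) | CCOC(=O)CC/C(C)=C/CC/C(CO[Si](c1ccccc1)(c1ccccc1)C(C)(C)C)=C\CC/C(C)=C\COS(C)(=O)=O | intermediate
19 | ethyl (4E,8E,12Z)-14-bromo-8-{[(tert-butyldiphenylsilyl)oxy]methyl}-4,12-dimethyltetradeca-4,8,12-trienoate | CCOC(=O)CC/C(C)=C/CC/C(CO[Si](c1ccccc1)(c1ccccc1)C(C)(C)C)=C\CC/C(C)=C\CBr | intermediate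
20 | 5-bromo-2-methylpent-2-ene | CC(C)=CCCBr | starting material
21 | propargyl alcohol | C#CCO | starting material
22 | (4-methylpent-3-en-1-yl)magnesium bromide (formed in the flask) | CC(C)=CCC[Mg]Br | intermediate
23 | cyclic alkenylmagnesium alkoxide, 3-(4-methylpent-3-en-1-yl)-2,5-dihydro-1,2-oxamagnesole (formed in the flask) | CC(C)=CCCC1=C[Mg]OC1 | intermediate
24 | (2Z)-3-iodo-2-(4-methylpent-3-en-1-yl)prop-2-en-1-ol | CC(C)=CCC/C(CO)=C/I | intermediate
25 | Z-alkenylmagnesium chloride alkoxide, chloromagnesium (2Z)-3-(chloromagnesio)-2-(4-methylpent-3-en-1-yl)prop-2-en-1-olate (formed in the flask from 24 by O–H deprotonation and iodine–magnesium exchange) | CC(C)=CCC/C(CO[Mg]Cl)=C/[Mg]Cl | intermediate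
26 | ethyl (4E,8E,12Z,15Z)-8-{[(tert-butyldiphenylsilyl)oxy]methyl}-16-(hydroxymethyl)-4,12,20-trimethylhenicosa-4,8,12,15,19-pentaenoate | CCOC(=O)CC/C(C)=C/CC/C(CO[Si](c1ccccc1)(c1ccccc1)C(C)(C)C)=C\CC/C(C)=C\C/C=C(\CO)CCC=C(C)C | intermediate
27 | seco acid, (4E,8E,12Z,15Z)-8-{[(tert-butyldiphenylsilyl)oxy]methyl}-16-(hydroxymethyl)-4,12,20-trimethylhenicosa-4,8,12,15,19-pentaenoic acid | OC(=O)CC/C(C)=C/CC/C(CO[Si](c1ccccc1)(c1ccccc1)C(C)(C)C)=C\CC/C(C)=C\C/C=C(\CO)CCC=C(C)C | intermediate
28 | mixed anhydride of 27 and 2,4,6-trichlorobenzoic acid (formed in the flask) | O=C(OC(=O)CC/C(C)=C/CC/C(CO[Si](c1ccccc1)(c1ccccc1)C(C)(C)C)=C\CC/C(C)=C\C/C=C(\CO)CCC=C(C)C)c1c(Cl)cc(Cl)cc1Cl | intermediate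
29 | 18-membered lactone, (5E,9E,13Z,16Z)-9-{[(tert-butyldiphenylsilyl)oxy]methyl}-5,13-dimethyl-17-(4-methylpent-3-en-1-yl)oxacyclooctadeca-5,9,13,16-tetraen-2-one | CC(C)=CCC/C1=C/C/C=C(/C)CC/C=C(/CO[Si](c2ccccc2)(c2ccccc2)C(C)(C)C)CC/C=C(\C)CCC(=O)OC1 | intermediate
30 | boron ketene acetal of 29 (C13 cis to the ring oxygen, trans-diazaborolidinyl on oxygen, ligand stereochemistry not shown here or in 31; formed in the flask) | CC(C)=CCC/C1=C/C/C=C(/C)CC/C=C(/CO[Si](c2ccccc2)(c2ccccc2)C(C)(C)C)CC/C=C(\C)C/C=C(/OB2N(S(=O)(=O)c3cc(C(F)(F)F)cc(C(F)(F)F)c3)C(c3ccccc3)C(c3ccccc3)N2S(=O)(=O)c2cc(C(F)(F)F)cc(C(F)(F)F)c2)OC1 | intermediate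
31 | acyloxyborane of acid 32 (formed in the flask, hydrolysed on work-up) | C=C(CCC=C(C)C)[C@H]1C/C=C(/C)CC/C=C(/CO[Si](c2ccccc2)(c2ccccc2)C(C)(C)C)CC/C=C(\C)C[C@@H]1C(=O)OB1N(S(=O)(=O)c2cc(C(F)(F)F)cc(C(F)(F)F)c2)C(c2ccccc2)C(c2ccccc2)N1S(=O)(=O)c1cc(C(F)(F)F)cc(C(F)(F)F)c1 | intermediate
32 | (1S,3E,7E,11Z,14S)-7-{[(tert-butyldiphenylsilyl)oxy]methyl}-3,11-dimethyl-14-(6-methylhepta-1,5-dien-2-yl)cyclotetradeca-3,7,11-triene-1-carboxylic acid (carboxyl on C14 of the overview numbering) | C=C(CCC=C(C)C)[C@H]1C/C=C(/C)CC/C=C(/CO[Si](c2ccccc2)(c2ccccc2)C(C)(C)C)CC/C=C(\C)C[C@@H]1C(=O)O | intermediate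
33 | O-acyl thiohydroxamate (2-thioxopyridin-1-yl ester) of 32 (formed in the flask) | C=C(CCC=C(C)C)[C@H]1C/C=C(/C)CC/C=C(/CO[Si](c2ccccc2)(c2ccccc2)C(C)(C)C)CC/C=C(\C)C[C@@H]1C(=O)On1ccccc1=S | intermediate
34 | tert-butyldiphenylsilyl ether of the target, (1R) with Z-C3=C4, E-C7=C8, E-C11=C12 in the overview numbering | C=C(CCC=C(C)C)[C@H]1C/C=C(/C)CC/C=C(/CO[Si](c2ccccc2)(c2ccccc2)C(C)(C)C)CC/C=C(\C)CC1 | intermediate
35 | CNP0237384.1, (1R)-configured 14-membered triene alcohol with Z-C3=C4(Me), E-C7=C8(CH2OH), E-C11=C12(Me) and the 6-methylhepta-1,5-dien-2-yl group on C1 | C=C(CCC=C(C)C)[C@H]1C/C=C(/C)CC/C=C(/CO)CC/C=C(\C)CC1 | target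

## Step count and risks

Total step count: 19 (steps 1–19).
Longest linear sequence: 17 steps from nerol (steps 1–3, 5–12, 14–19).

Steps most likely to fail:

1. Step 17. The boron ligand may discriminate the two alkene faces poorly inside the constrained macrocyclic transition state, or soft enolisation of the unactivated lactone may be too slow. The fallback gives up reagent control for a thermal silyl-ketene-acetal ring contraction followed by resolution. It sets out from 29: LiN(i-Pr)2 and TBSCl in THF/HMPA at −78 °C give the tert-butyldimethylsilyl ketene acetal F1, which on warming in toluene rearranges to the silyl ester F2, hydrolysed on work-up to the racemic acid F3. Esterification of F3 with (R)-pantolactone (DCC, DMAP) gives diastereomeric esters, from which the pantolactone ester of the (1S)-acid F4 is separated by chromatography (C14 epimers need not be parted). LiOH hydrolysis of F4 comes back to the route at 32 (or its C14 epimer, which serves equally in step 18).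

2. Step 14. The iodine–magnesium exchange may stay incomplete, the copper intermediate may attack the γ carbon C4 or let the Z-C3=C4 geometry equilibrate, or the organomagnesium may add to the ester. The fallback replaces the magnesium/copper substitution by a palladium-catalysed Negishi alkenyl–allyl coupling. It sets out from 24: TBSCl and imidazole give the silyl ether F5; t-BuLi in Et2O at −78 °C followed by ZnBr2 gives the alkenylzinc bromide F6; Pd(PPh3)4 (zerovalent palladium, 5 mol%) and bromide 19 in THF at rt give the coupled bis-silyl ether F7 with attack at the primary carbon and retention of both alkene geometries. PPTS in EtOH removes the primary TBS group beside the TBDPS group and comes back to the route at 26.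

3. Step 16. Intermolecular acylation to diolide and oligomers may outrun ring closure of the activated acid. The fallback activates the alcohol instead of the acid: from 27, a Mitsunobu macrolactonisation (PPh3, diisopropyl azodicarboxylate, toluene/THF, slow addition, high dilution) lets the carboxylate displace the oxyphosphonium group at the primary carbon C16 and comes back to the route at 29 directly.

## Further compounds

F1 | step 17 | tert-butyldimethylsilyl ketene acetal of lactone 29 | CC(C)=CCC/C1=C/C/C=C(/C)CC/C=C(/CO[Si](c2ccccc2)(c2ccccc2)C(C)(C)C)CC/C=C(\C)CC=C(O[Si](C)(C)C(C)(C)C)OC1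
F2 | step 17 | tert-butyldimethylsilyl ester of the racemic ring-contracted acid | C=C(CCC=C(C)C)C1C/C=C(/C)CC/C=C(/CO[Si](c2ccccc2)(c2ccccc2)C(C)(C)C)CC/C=C(\C)CC1C(=O)O[Si](C)(C)C(C)(C)C
F3 | step 17 | racemic ring-contracted acid (racemic 32, C14 epimers possible) | C=C(CCC=C(C)C)C1C/C=C(/C)CC/C=C(/CO[Si](c2ccccc2)(c2ccccc2)C(C)(C)C)CC/C=C(\C)CC1C(=O)O
F4 | step 17 | (R)-pantolactone ester of the (1S)-configured acid | C=C(CCC=C(C)C)[C@H]1C/C=C(/C)CC/C=C(/CO[Si](c2ccccc2)(c2ccccc2)C(C)(C)C)CC/C=C(\C)CC1C(=O)O[C@H]1C(=O)OCC1(C)C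
F5 | step 14 | tert-butyldimethylsilyl ether of iodide 24 | CC(C)=CCC/C(CO[Si](C)(C)C(C)(C)C)=C/I
F6 | step 14 | alkenylzinc bromide from F5 | CC(C)=CCC/C(CO[Si](C)(C)C(C)(C)C)=C/[Zn]Br
F7 | step 14 | tert-butyldimethylsilyl ether of 26 | CCOC(=O)CC/C(C)=C/CC/C(CO[Si](c1ccccc1)(c1ccccc1)C(C)(C)C)=C\CC/C(C)=C\C/C=C(\CO[Si](C)(C)C(C)(C)C)CCC=C(C)C
F0 | step 16 | none | none
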